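## Analysis of the target

Kanzonol I is a (3R)-isoflavan. Ring C (O1, C2, C3, C4, C4a, C8a) is a chroman fused to ring A, which carries methoxy groups at C5 and C7, a prenyl group at C6 between them, and hydrogen at C8. C3 bears ring B (C1' on C3), a resorcinol unit whose C2' oxygen and C3' carbon are bridged by a 2,2-dimethyl-2H-pyran (ring D), while the C4' hydroxyl is free. C3 is the only stereocentre. It lies between two methylene groups and has no carbonyl or heteroatom neighbour, so it cannot epimerise once the chroman exists, but it also offers no handle of its own for asymmetric induction. The prenyl alkene and the styrene-like alkene of ring D do not tolerate strong acid, electrophilic halogen or undirected hydrogenation, and the electron-rich arenes and the free phenol are easily oxidised. The synthesis is hard on two counts. Hydrogen must be added enantioselectively across one C=C bond while two others survive. Three regiochemical questions must also be settled: prenyl between the methoxy groups, O1 and C4 ortho to each other with C8 free, and ring D on O2'/C3' rather than on O4'. The feature used here is that O1 and C4 sit on the adjacent ring-A carbons C8a and C4a, with the C5 methoxy group next to C4a. An aryne across C4a–C8a is polarised by that methoxy group so that an oxygen nucleophile bonds to C8a and its carbon partner to C4a, and the phenol from which this aryne derives is symmetric, so only one precursor can form.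

## Retrosynthetic reasoning

**27 to 26.** The C4' hydroxyl is carried as a methoxymethyl ether and unmasked last. The acetal survives fluoride, enolates, hydrides, hydrogenation and Mitsunobu conditions, and leaves under acid mild enough for the two alkenes.

**26 to 25.** The O1–C2 ether bond is cut to give a phenol and a primary alcohol. The forward step is a dehydrative ring closure at a primary carbon that does not touch C3. This bond is chosen because it is the one that the reduction in step 12 has to break anyway.

**25 to 24.** The C3–H and C4–H bonds are removed to give the Z-allylic alcohol 24. The primary hydroxyl on C2 is the only coordinating group near any of the three alkenes. A hydroxyl-directed hydrogenation can therefore reduce C3=C4 alone and set C3 at a non-epimerisable oxidation level.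

**24 to 23.** The diol is the reductive opening product of the 3-arylcoumarin 23. The lactone ring fixes C2 and C4a cis on the double bond, so the Z geometry needed for the directed hydrogenation comes for free.

**23 to 10, 17 and 18 (key disconnection).** All four ring-C bonds that lie outside the aromatic fragments are cut: O1–C8a, C4–C4a, C3=C4 and O1–C2. Ring A becomes an aryne released from silyl triflate 10. O1 and C4 come from formamide 18. C2, C3 and rings B and D come from arylacetate 17. The cut is made here because it joins two fragments of equal size without creating a stereocentre, and because the C5 methoxy group decides the orientation. The forward reaction must insert the aryne into the C=O bond of 18 and then condense the resulting quinone methide with the enolate of 17.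

**10 to 8, 7 and 6.** The C4a–Si bond is traced to an oxygen-to-carbon silyl shift in the ortho-lithiated silyl ether of bromophenol 7. Compound 7 comes from 6 by bromination at one of its two equivalent free positions.

**6 to 5, then 2 and 3, then 1.** The C6–prenyl bond is cut. The carbon between the two methoxy groups is the most acidic ring position once the phenol of 1 is masked as the hindered silyl ether 2. The metalated arene is then alkylated by 3.

**17 to 16.** The C1'–CH2 bond is formed by coupling the aryl bromide 16 with a two-carbon zinc ester enolate. This installs the acetate unit in one step at the position fixed by the bromine.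

**16 to 15, then 12 and 13, then 11.** Ring D is opened to the aryl propargyl ether 15. Its rearrangement can only reach C3', because the other ortho position carries bromine. Compound 15 comes from phenol 12 and alcohol 13 (activated as 14). Compound 12 comes from 11 by protecting the oxygen para to bromine.

## Alternatives that were turned down

**Alternative 1:** The isoflavan is reached through a pterocarpan. C3–C1' and C4–O2' are disconnected together, and the C4–O2' bond is cut again later by reduction.
- Key step: the ring-A chromene A2 and the iodophenol A3 combine under Pd(OAc)2, a chiral bis(phosphine) and Ag2CO3. The aryl group adds to C3 and the phenol oxygen to C4, giving the cis-fused pterocarpan A1.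
- After the key step: reductive opening gives the 2'-hydroxyisoflavan A4, on which ring D is then built by propargylation and rearrangement.
- For: the C3–C1' bond and the stereocentre are made in one catalytic step. A2 is fewer steps from phenol 6 than the aryne precursor 10. The ring-B oxygens are told apart automatically, because only O2' is released by the ring opening. On these three points it is stronger than the chosen route.
- Against: the enantio-determining insertion of an aryl–palladium into a cyclic styrene has no chelating anchor, so facial control by the ligand is the weak point. The benzylic C–O bond must be cleaved by electron transfer, because catalytic hydrogenolysis would saturate the prenyl group. Ring D has to be built late, on the complete skeleton.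
- Comparison: the chosen route offers a hydrogenation steered by a bound hydroxyl group and a ring D that is in place before the fragments meet.

**Alternative 2:** C3–C4 and O1–C2 are disconnected to a ring-A ortho-quinone methide and a ring-B arylacetaldehyde.
- Key step: the enamine of aldehyde A6 with a diarylprolinol silyl ether adds to the quinone methide released from sulfone A7 by Na2CO3. The phenoxide then closes to the lactol A5, which is reduced and cyclised afterwards.
- For: C3 is set in the C–C bond-forming step by a cheap catalyst. A7 is one step from phenol 6, so the ring-A branch is clearly shorter than in the chosen route.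
- Against: C3 is created alpha to an aldehyde-level carbon that also carries an aryl group. It can racemise through the open hydroxy-aldehyde form under the basic, amine-containing conditions until the lactol is reduced. A6 is an electron-rich, easily enolised and oxidised aldehyde. The quinone methide is unsubstituted at its methide carbon and prone to oligomerise.
- Comparison: the chosen route is longer on ring A, but C3 is generated at the alcohol oxidation level, where it is configurationally stable, and its fragments 10 and 17 are storable.

**Alternative 3:** Ring B is not brought in but grown on a chiral chroman.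
- Key step: irradiation of the diazo ketone A9 gives a vinylketene by Wolff rearrangement. This adds to the siloxyalkyne A10, and four-electron ring opening followed by six-electron ring closure gives the phenol A8, with free O2' and silylated O4'. Ring D is annulated afterwards.
- For: the two ring-B oxygens are differentiated by construction, which is better than the selective protection in step 7 of the chosen route. C3 is already in place and cannot be affected.
- Against: the stereochemical problem is only moved to an enantiopure 3-substituted chroman bearing the full ring-A substitution, which needs its own asymmetric step. The diazo ketone requires several steps. The ketene and carbene intermediates are generated next to a prenyl alkene. A benzene ring is built atom by atom although ring B is a commercial resorcinol.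
- Comparison: the chosen route is far more convergent and shorter, at the price of one selectivity question on ring B.

Key step: step 11

Assumption: the ability of Ru(OAc)2(BINAP) to distinguish the enantiofaces of the HO–C–C=C unit of geraniol and nerol is taken to hold for the 2-aryl allylic alcohol 24. The BINAP enantiomer is chosen to deliver the (3R) series.

## Route

Step 1
Reactants: 1 3,5-dimethoxyphenol
Product: 2 (3,5-dimethoxyphenoxy)tri(propan-2-yl)silane
Conditions: i-Pr3SiCl, imidazole, DMF, 25 °C
Reagents that add atoms: chlorotri(propan-2-yl)silane, CC(C)[Si](Cl)(C(C)C)C(C)C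
Why: Imidazole-promoted O-silylation of a phenol; the bulky silyl ether masks the acidic OH and is a poor metalation director, which leaves the position between the two methoxy groups as the preferred site in step 2.

Step 2
Reactants: 2 (3,5-dimethoxyphenoxy)tri(propan-2-yl)silane; 3 prenyl bromide (1-bromo-3-methylbut-2-ene)
Product: 5 [3,5-dimethoxy-4-(3-methylbut-2-en-1-yl)phenoxy]tri(propan-2-yl)silane, via aryllithium 4 (not isolated)
Conditions: n-BuLi, THF, 0 to 25 °C; then 3, −78 to 25 °C
Reagents that add atoms: none
Why: Directed ortho-metalation: both methoxy groups coordinate lithium and acidify the C–H between them, whereas the hindered silyl ether does not direct; the aryllithium 4 then displaces bromide at the primary carbon of 3 (SN2), which gives the linear prenyl group.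

Step 3
Reactants: 5 [3,5-dimethoxy-4-(3-methylbut-2-en-1-yl)phenoxy]tri(propan-2-yl)silane
Product: 6 3,5-dimethoxy-4-(3-methylbut-2-en-1-yl)phenol
Conditions: Bu4NF, AcOH, THF, 0 °C
Reagents that add atoms: none
Why: Fluoride cleaves the aryl Si–O bond; acetic acid protonates the phenoxide at once, so the electron-rich phenol is not left as an air-sensitive anion.

Step 4
Reactants: 6 3,5-dimethoxy-4-(3-methylbut-2-en-1-yl)phenol
Product: 7 2-bromo-3,5-dimethoxy-4-(3-methylbut-2-en-1-yl)phenol
Conditions: NBS (1.0 equiv), CH2Cl2, −78 °C
Reagents that add atoms: N-bromosuccinimide, O=C1CCC(=O)N1Br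
Why: Electrophilic aromatic bromination; the only free ring positions are the two equivalent carbons ortho to OH and flanked by methoxy groups, and this phloroglucinol-type ring should react at −78 °C much faster than the trisubstituted alkene, while one equivalent of reagent limits dibromination.

Step 5
Reactants: 7 2-bromo-3,5-dimethoxy-4-(3-methylbut-2-en-1-yl)phenol
Product: 8 [2-bromo-3,5-dimethoxy-4-(3-methylbut-2-en-1-yl)phenoxy]trimethylsilane
Conditions: (Me3Si)2NH, THF, 65 °C; volatiles removed
Reagents that add atoms: 1,1,1,3,3,3-hexamethyldisilazane, C[Si](C)(C)N[Si](C)(C)C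
Why: Salt-free O-silylation of the phenol, driven by loss of ammonia; the crude silyl ether is dry and ready for the anionic rearrangement.

Step 6
Reactants: 8 [2-bromo-3,5-dimethoxy-4-(3-methylbut-2-en-1-yl)phenoxy]trimethylsilane
Product: 10 3,5-dimethoxy-4-(3-methylbut-2-en-1-yl)-2-(trimethylsilyl)phenyl trifluoromethanesulfonate, via lithium silylphenoxide 9 (not isolated)
Conditions: n-BuLi, THF, −78 °C; then Tf2O, −78 to 0 °C
Reagents that add atoms: trifluoromethanesulfonic anhydride, O=S(=O)(OS(=O)(=O)C(F)(F)F)C(F)(F)F
Why: Bromine–lithium exchange is faster than any deprotonation at −78 °C; the ortho-lithiated silyl ether undergoes the 1,3 oxygen-to-carbon silyl shift (retro-Brook rearrangement) to phenoxide 9, which is O-sulfonylated; this is the standard way to ortho-silylaryl triflates, and the symmetry of 6 means only one isomer can form.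

Step 7
Reactants: 11 4-bromoresorcinol (4-bromobenzene-1,3-diol)
Product: 12 2-bromo-5-(methoxymethoxy)phenol
Conditions: NaH (2.2 equiv), DMF, 0 °C; then MeOCH2Cl (1.0 equiv), −20 to 0 °C
Reagents that add atoms: chloromethyl methyl ether, COCCl
Why: Williamson-type O-alkylation of the bis-phenoxide; the oxygen para to bromine is both the more basic and the less hindered, so it should be alkylated first, and one equivalent of the chloride leaves the ortho-bromo phenoxide free; the regiochemistry is to be confirmed by NOE from the OCH2O protons to two ring protons.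

Step 8
Reactants: 12 2-bromo-5-(methoxymethoxy)phenol; 13 2-methylbut-3-yn-2-ol
Product: 15 1-bromo-4-(methoxymethoxy)-2-[(2-methylbut-3-yn-2-yl)oxy]benzene, via propargylic trifluoroacetate 14 (not isolated)
Conditions: 13, (CF3CO)2O, DBU, MeCN, −5 °C; then 12, DBU, CuCl2·2H2O (cat.), MeCN, 0 °C
Reagents that add atoms: none
Why: Copper-catalysed propargylic etherification: the trifluoroacetate 14 made in the flask ionises through a copper acetylide to a copper allenylidene, which the phenoxide attacks at the tertiary carbon; the method is suited to hindered ortho-substituted phenols and gives O-alkylation only.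

Step 9
Reactants: 15 1-bromo-4-(methoxymethoxy)-2-[(2-methylbut-3-yn-2-yl)oxy]benzene
Product: 16 8-bromo-5-(methoxymethoxy)-2,2-dimethyl-2H-chromene
Conditions: o-xylene, 140 °C
Reagents that add atoms: none
Why: Aromatic propargyl Claisen rearrangement to the only free ortho carbon (the one between the two oxygens, since the other carries bromine), followed by tautomerisation, 1,5-hydrogen shift and oxa-6π electrocyclisation, which closes ring D with unambiguous regiochemistry.

Step 10
Reactants: 16 8-bromo-5-(methoxymethoxy)-2,2-dimethyl-2H-chromene
Product: 17 methyl 2-[5-(methoxymethoxy)-2,2-dimethyl-2H-chromen-8-yl]acetate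
Conditions: BrZnCH2CO2Me (from BrCH2CO2Me, Zn dust, THF), Pd2(dba)3 (cat.), XPhos (cat.), THF, 60 °C
Reagents that add atoms: bromo(2-methoxy-2-oxoethyl)zinc, COC(=O)C[Zn]Br
Why: Negishi-type palladium-catalysed alpha-arylation of a Reformatsky reagent; the weakly basic zinc enolate tolerates the acetal and does not self-condense, and the bulky biarylphosphine on zerovalent palladium favours oxidative addition to the electron-rich bromide and reductive elimination over Heck reaction at the ring-D alkene.

Step 11
Reactants: 10 3,5-dimethoxy-4-(3-methylbut-2-en-1-yl)-2-(trimethylsilyl)phenyl trifluoromethanesulfonate; 17 methyl 2-[5-(methoxymethoxy)-2,2-dimethyl-2H-chromen-8-yl]acetate; 18 N,N-dimethylformamide (reactant and solvent)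
Product: 23 5,7-dimethoxy-3-[5-(methoxymethoxy)-2,2-dimethyl-2H-chromen-8-yl]-6-(3-methylbut-2-en-1-yl)-2H-chromen-2-one, via aryne 19 (not isolated), via amino ortho-quinone methide 20 (not isolated), via potassium enolate 21 (not isolated), via aminolactone 22 (not isolated)
Conditions: 10, CsF, 18 (dilute, about 0.03 M), 25 °C; then transferred into 21 [17, KN(SiMe3)2, THF, −78 °C], −40 to 50 °C
Reagents that add atoms: none
Why: Fluoride attacks the silicon of 10 and triflate leaves, giving aryne 19, whose C4a–C8a triple bond is distorted by the sigma-withdrawing C5 methoxy group so that the carbonyl oxygen of 18 bonds to C8a, the unhindered terminus, and the developing C4a carbanion, stabilised by the neighbouring C–O dipole, closes onto the iminium carbon (formal 2+2 addition that forms O1–C8a and C4–C4a). The benzoxete opens by four-electron electrocyclic cleavage to the amino ortho-quinone methide 20, which behaves as a phenoxide–iminium. Enolate 21 adds to its exocyclic carbon (Mannich-type, forming C3–C4), the freed phenoxide attacks the methyl ester in a 6-exo-trig acyl substitution (O1–C2) to give aminolactone 22, and E1cB loss of dimethylamine from the acidic C3–H gives the conjugated coumarin; if elimination runs ahead of lactonisation, reversible amine addition lets the acrylate geometry adjust, and any 20 hydrolysed by trace water still condenses with 21 as the salicylaldehyde. The closest known reaction type is the three-component coupling of arynes, formamides and ester enolates or active methylene compounds to coumarins. Ring C is closed by lactonisation after two intermolecular bond formations, and no stereocentre is created. The step needs regioselectivity, which the C5 methoxy group secures (the C7 methoxy group is remote from both aryne carbons), and chemoselectivity for insertion of 18 over direct arylation of the enolate, which is secured by generating the aryne in neat 18 at high dilution before 21 is introduced.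

Step 12
Reactants: 23 5,7-dimethoxy-3-[5-(methoxymethoxy)-2,2-dimethyl-2H-chromen-8-yl]-6-(3-methylbut-2-en-1-yl)-2H-chromen-2-one
Product: 24 (2Z)-3-[6-hydroxy-2,4-dimethoxy-3-(3-methylbut-2-en-1-yl)phenyl]-2-[5-(methoxymethoxy)-2,2-dimethyl-2H-chromen-8-yl]prop-2-en-1-ol
Conditions: i-Bu2AlH (5 equiv), CH2Cl2, −78 to −20 °C; aq. KNaC4H4O6 work-up
Reagents that add atoms: none
Why: Hydride reduction of the lactone to the lactol aluminate, which opens to the enal phenoxide and is reduced again in 1,2-fashion by the aluminium hydride; the Z geometry (CH2OH cis to ring A) is inherited from the ring, and the neutral tartrate work-up avoids acid-promoted cyclodehydration of the electron-rich diol.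

Step 13
Reactants: 24 (2Z)-3-[6-hydroxy-2,4-dimethoxy-3-(3-methylbut-2-en-1-yl)phenyl]-2-[5-(methoxymethoxy)-2,2-dimethyl-2H-chromen-8-yl]prop-2-en-1-ol
Product: 25 (2R)-3-[6-hydroxy-2,4-dimethoxy-3-(3-methylbut-2-en-1-yl)phenyl]-2-[5-(methoxymethoxy)-2,2-dimethyl-2H-chromen-8-yl]propan-1-ol
Conditions: Ru(OAc)2(BINAP) (cat., the enantiomer found in a two-run screen to give (R)-25), H2 (100 atm), MeOH/CH2Cl2, 30 °C
Reagents that add atoms: none
Why: Hydroxyl-directed asymmetric hydrogenation of an allylic alcohol: the primary alkoxide binds divalent ruthenium and hydrogen is delivered to the chelated C3=C4 bond only, while the prenyl and ring-D alkenes have no anchoring group and should not be reduced, as in the geraniol-to-citronellol case. The BINAP complex must add hydrogen to the face of the HO–C–C=C unit that, in the Z-alkene of 24, gives the (R) configuration at C3, and the sense is to be confirmed on the product.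

Step 14
Reactants: 25 (2R)-3-[6-hydroxy-2,4-dimethoxy-3-(3-methylbut-2-en-1-yl)phenyl]-2-[5-(methoxymethoxy)-2,2-dimethyl-2H-chromen-8-yl]propan-1-ol
Product: 26 (3R)-5,7-dimethoxy-3-[5-(methoxymethoxy)-2,2-dimethyl-2H-chromen-8-yl]-6-(3-methylbut-2-en-1-yl)-3,4-dihydro-2H-chromene
Conditions: PPh3, DIAD, THF, 0 to 25 °C
Reagents that add atoms: none
Why: Intramolecular Mitsunobu etherification: the phenol is acidic enough to protonate the betaine and displaces the activated primary oxygen in a 6-exo-tet closure of O1–C2; C3 is not a reacting centre, so its configuration is kept.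

Step 15
Reactants: 26 (3R)-5,7-dimethoxy-3-[5-(methoxymethoxy)-2,2-dimethyl-2H-chromen-8-yl]-6-(3-methylbut-2-en-1-yl)-3,4-dihydro-2H-chromene
Product: 27 kanzonol I, 8-[(3R)-5,7-dimethoxy-6-(3-methylbut-2-en-1-yl)-3,4-dihydro-2H-chromen-3-yl]-2,2-dimethyl-2H-chromen-5-ol
Conditions: HCl (3 M aq.), MeOH/THF, 25 °C
Reagents that add atoms: none
Why: Acid-catalysed cleavage of a phenolic methoxymethyl acetal by transfer to methanol, which proceeds at room temperature; ring A has no free hydroxyl next to the prenyl group, so no chroman can form there, and C3 has no pathway for epimerisation.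

## Compound list

1 | 3,5-dimethoxyphenol | COc1cc(O)cc(OC)c1 | starting material
2 | (3,5-dimethoxyphenoxy)tri(propan-2-yl)silane | COc1cc(O[Si](C(C)C)(C(C)C)C(C)C)cc(OC)c1 | intermediate
3 | prenyl bromide (1-bromo-3-methylbut-2-ene) | CC(C)=CCBr | starting material
4 | {2,6-dimethoxy-4-[tri(propan-2-yl)silyloxy]phenyl}lithium (not isolated) | [Li]c1c(OC)cc(O[Si](C(C)C)(C(C)C)C(C)C)cc1OC | intermediate
5 | [3,5-dimethoxy-4-(3-methylbut-2-en-1-yl)phenoxy]tri(propan-2-yl)silane | COc1cc(O[Si](C(C)C)(C(C)C)C(C)C)cc(OC)c1CC=C(C)C | intermediate
6 | 3,5-dimethoxy-4-(3-methylbut-2-en-1-yl)phenol | COc1cc(O)cc(OC)c1CC=C(C)C | intermediate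
7 | 2-bromo-3,5-dimethoxy-4-(3-methylbut-2-en-1-yl)phenol | COc1cc(O)c(Br)c(OC)c1CC=C(C)C | intermediate
8 | [2-bromo-3,5-dimethoxy-4-(3-methylbut-2-en-1-yl)phenoxy]trimethylsilane | COc1cc(O[Si](C)(C)C)c(Br)c(OC)c1CC=C(C)C | intermediate
9 | lithium 3,5-dimethoxy-4-(3-methylbut-2-en-1-yl)-2-(trimethylsilyl)phenoxide (not isolated) | [Li+].COc1cc([O-])c([Si](C)(C)C)c(OC)c1CC=C(C)C | intermediate
10 | 3,5-dimethoxy-4-(3-methylbut-2-en-1-yl)-2-(trimethylsilyl)phenyl trifluoromethanesulfonate | COc1cc(OS(=O)(=O)C(F)(F)F)c([Si](C)(C)C)c(OC)c1CC=C(C)C | intermediate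
11 | 4-bromoresorcinol (4-bromobenzene-1,3-diol) | Oc1ccc(Br)c(O)c1 | starting material
12 | 2-bromo-5-(methoxymethoxy)phenol | COCOc1ccc(Br)c(O)c1 | intermediate
13 | 2-methylbut-3-yn-2-ol | CC(C)(O)C#C | starting material
14 | 2-methylbut-3-yn-2-yl trifluoroacetate (not isolated) | CC(C)(OC(=O)C(F)(F)F)C#C | intermediate
15 | 1-bromo-4-(methoxymethoxy)-2-[(2-methylbut-3-yn-2-yl)oxy]benzene | COCOc1ccc(Br)c(OC(C)(C)C#C)c1 | intermediate
16 | 8-bromo-5-(methoxymethoxy)-2,2-dimethyl-2H-chromene | COCOc1ccc(Br)c2c1C=CC(C)(C)O2 | intermediate
17 | methyl 2-[5-(methoxymethoxy)-2,2-dimethyl-2H-chromen-8-yl]acetate | COC(=O)Cc1ccc(OCOC)c2c1OC(C)(C)C=C2 | intermediate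
18 | N,N-dimethylformamide | CN(C)C=O | starting material
19 | 1,2-didehydro-3,5-dimethoxy-4-(3-methylbut-2-en-1-yl)benzene, the ring-A aryne (not isolated) | COC1=CC#CC(OC)=C1CC=C(C)C | intermediate
20 | 6-[(dimethylamino)methylidene]-3,5-dimethoxy-4-(3-methylbut-2-en-1-yl)cyclohexa-2,4-dien-1-one (not isolated; in equilibrium with its benzoxete) | CN(C)C=C1C(=O)C=C(OC)C(CC=C(C)C)=C1OC | intermediate
21 | potassium 1-methoxy-2-[5-(methoxymethoxy)-2,2-dimethyl-2H-chromen-8-yl]ethen-1-olate (not isolated) | [K+].COC([O-])=Cc1ccc(OCOC)c2c1OC(C)(C)C=C2 | intermediate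
22 | 4-(dimethylamino)-5,7-dimethoxy-3-[5-(methoxymethoxy)-2,2-dimethyl-2H-chromen-8-yl]-6-(3-methylbut-2-en-1-yl)-3,4-dihydro-2H-chromen-2-one (not isolated; diastereomer mixture) | COc1cc2c(c(OC)c1CC=C(C)C)C(N(C)C)C(c1ccc(OCOC)c3c1OC(C)(C)C=C3)C(=O)O2 | intermediate
23 | 5,7-dimethoxy-3-[5-(methoxymethoxy)-2,2-dimethyl-2H-chromen-8-yl]-6-(3-methylbut-2-en-1-yl)-2H-chromen-2-one | COc1cc2c(c(OC)c1CC=C(C)C)C=C(c1ccc(OCOC)c3c1OC(C)(C)C=C3)C(=O)O2 | intermediate
24 | (2Z)-3-[6-hydroxy-2,4-dimethoxy-3-(3-methylbut-2-en-1-yl)phenyl]-2-[5-(methoxymethoxy)-2,2-dimethyl-2H-chromen-8-yl]prop-2-en-1-ol | OC/C(c1ccc(OCOC)c2c1OC(C)(C)C=C2)=C\c1c(O)cc(OC)c(CC=C(C)C)c1OC | intermediate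
25 | (2R)-3-[6-hydroxy-2,4-dimethoxy-3-(3-methylbut-2-en-1-yl)phenyl]-2-[5-(methoxymethoxy)-2,2-dimethyl-2H-chromen-8-yl]propan-1-ol | OC[C@@H](c1ccc(OCOC)c2c1OC(C)(C)C=C2)Cc1c(O)cc(OC)c(CC=C(C)C)c1OC | intermediate
26 | (3R)-5,7-dimethoxy-3-[5-(methoxymethoxy)-2,2-dimethyl-2H-chromen-8-yl]-6-(3-methylbut-2-en-1-yl)-3,4-dihydro-2H-chromene | COc1cc2c(c(OC)c1CC=C(C)C)C[C@H](c1ccc(OCOC)c3c1OC(C)(C)C=C3)CO2 | intermediate
27 | kanzonol I, 8-[(3R)-5,7-dimethoxy-6-(3-methylbut-2-en-1-yl)-3,4-dihydro-2H-chromen-3-yl]-2,2-dimethyl-2H-chromen-5-ol | COc1cc2c(c(OC)c1CC=C(C)C)C[C@H](c1ccc(O)c3c1OC(C)(C)C=C3)CO2 | target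

## Step count and least certain steps

Total: 15 steps. Longest linear sequence: 11 steps (steps 1 to 6 and 11 to 15, from 1). The ring-B branch (steps 7 to 10) has 4 steps and joins at step 11.

**Step 11 (key step).**
- What may go wrong: the aryne–formamide adduct 20 may be consumed by further aryne (O-arylation or cycloaddition) before the enolate arrives. If the enolate is present too early, it may be arylated directly on carbon by the aryne. Loss of dimethylamine from 22 may stall.
- Fallback: the same aryne insertion is used, but the condensation is done stepwise. It sets out from 10 and 17 and returns at 23. Treatment of 10 with CsF in 18 followed by aqueous work-up hydrolyses 20 to 6-hydroxy-2,4-dimethoxy-3-(3-methylbut-2-en-1-yl)benzaldehyde F1. Saponification of 17 (LiOH, THF/water) gives 2-[5-(methoxymethoxy)-2,2-dimethyl-2H-chromen-8-yl]acetic acid F2. A Perkin–Oglialoro condensation of F1 with F2 (Ac2O, Et3N, 110 °C) acylates the phenol, closes C3–C4 by intramolecular aldol reaction and dehydrates to 23.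

**Step 13.**
- What may go wrong: turnover may be slow because the trisubstituted alkene carries two ortho-substituted aryl groups. Facial selectivity may be poor, because the aryl group on the carbinol-bearing alkene carbon occupies a region of the catalyst that the geraniol model does not probe. The electron-rich diol 24 may cyclodehydrate to the 2H-chromene. The allylic alcohol may isomerise to the aldehyde if the hydrogen pressure is too low.
- Fallback: this sets out from 23, bypasses 24 and returns at 25. Conjugate reduction of the coumarin C3=C4 bond with copper hydride ([(Ph3P)CuH]6 (cat.), polymethylhydrosiloxane, toluene) gives racemic 5,7-dimethoxy-3-[5-(methoxymethoxy)-2,2-dimethyl-2H-chromen-8-yl]-6-(3-methylbut-2-en-1-yl)-3,4-dihydro-2H-chromen-2-one F3. Its C3–H is alpha to the lactone carbonyl and to ring B, so it equilibrates under base. Hydrogenation of the lactone carbonyl under dynamic kinetic resolution (H2, KOt-Bu, the catalyst formed from [Ir(cod)Cl]2 and a chiral spiro pyridine-aminophosphine ligand, with the ligand antipode chosen to give the R alcohol) is carbonyl-selective, leaves the C=C bonds alone and gives 25.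

**Step 7.**
- What may go wrong: the oxygen ortho to bromine may be alkylated instead, or both oxygens may react, because the two phenoxides differ only moderately in basicity and hindrance.
- Fallback: the oxygens are differentiated by size and the protecting group is exchanged later. It sets out from 11 and returns at 16. Silylation with i-Pr3SiCl and imidazole should select the unhindered hydroxyl and give 2-bromo-5-[tri(propan-2-yl)silyloxy]phenol F4. Propargylation with 14 under the conditions of step 8 gives {4-bromo-3-[(2-methylbut-3-yn-2-yl)oxy]phenoxy}tri(propan-2-yl)silane F5. Heating as in step 9 gives [(8-bromo-2,2-dimethyl-2H-chromen-5-yl)oxy]tri(propan-2-yl)silane F6. Bu4NF releases 8-bromo-2,2-dimethyl-2H-chromen-5-ol F7, and MeOCH2Cl with i-Pr2NEt gives 16.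

**Step 4.**
- What may go wrong: electrophilic bromine may add to the prenyl alkene, or both ortho positions may be brominated.
- Fallback: no electrophilic halogen is used. It sets out from 6 and returns at 10, bypassing 7 and 8. Reaction of 6 with isopropyl isocyanate (Et3N) gives 3,5-dimethoxy-4-(3-methylbut-2-en-1-yl)phenyl N-(propan-2-yl)carbamate F8. N-Silylation in the flask (Me3SiOTf, TMEDA), carbamate-directed ortho-lithiation (n-BuLi, TMEDA, −78 °C) and Me3SiCl give 3,5-dimethoxy-4-(3-methylbut-2-en-1-yl)-2-(trimethylsilyl)phenyl N-(propan-2-yl)carbamate F9. Cleavage of the carbamate with Et2NH and DBU in MeCN, then PhNTf2 in the same flask, gives 10.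

**Step 10.**
- What may go wrong: oxidative addition to the electron-rich bromide may be slow, so that the zinc enolate is protonated or self-condenses and the bromide is reduced.
- Fallback: the acetate carbon is introduced as a malonate. It sets out from 16 and returns at 17. Arylation of dimethyl malonate (Pd(OAc)2, P(t-Bu)3, K3PO4, toluene, 80 °C) gives dimethyl 2-[5-(methoxymethoxy)-2,2-dimethyl-2H-chromen-8-yl]propanedioate F10. Krapcho dealkoxycarbonylation (LiCl, wet DMSO, 130 °C) gives 17.

## Further compounds

F1 | step 11 | 6-hydroxy-2,4-dimethoxy-3-(3-methylbut-2-en-1-yl)benzaldehyde | COc1cc(O)c(C=O)c(OC)c1CC=C(C)C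
F2 | step 11 | 2-[5-(methoxymethoxy)-2,2-dimethyl-2H-chromen-8-yl]acetic acid | OC(=O)Cc1ccc(OCOC)c2c1OC(C)(C)C=C2
F3 | step 13 | racemic 5,7-dimethoxy-3-[5-(methoxymethoxy)-2,2-dimethyl-2H-chromen-8-yl]-6-(3-methylbut-2-en-1-yl)-3,4-dihydro-2H-chromen-2-one | COc1cc2c(c(OC)c1CC=C(C)C)CC(c1ccc(OCOC)c3c1OC(C)(C)C=C3)C(=O)O2
F4 | step 7 | 2-bromo-5-[tri(propan-2-yl)silyloxy]phenol | CC(C)[Si](Oc1ccc(Br)c(O)c1)(C(C)C)C(C)C
F5 | step 7 | {4-bromo-3-[(2-methylbut-3-yn-2-yl)oxy]phenoxy}tri(propan-2-yl)silane | CC(C)[Si](Oc1ccc(Br)c(OC(C)(C)C#C)c1)(C(C)C)C(C)C
F6 | step 7 | [(8-bromo-2,2-dimethyl-2H-chromen-5-yl)oxy]tri(propan-2-yl)silane | CC(C)[Si](Oc1ccc(Br)c2c1C=CC(C)(C)O2)(C(C)C)C(C)C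
F7 | step 7 | 8-bromo-2,2-dimethyl-2H-chromen-5-ol | Oc1ccc(Br)c2c1C=CC(C)(C)O2
F8 | step 4 | 3,5-dimethoxy-4-(3-methylbut-2-en-1-yl)phenyl N-(propan-2-yl)carbamate | COc1cc(OC(=O)NC(C)C)cc(OC)c1CC=C(C)C
F9 | step 4 | 3,5-dimethoxy-4-(3-methylbut-2-en-1-yl)-2-(trimethylsilyl)phenyl N-(propan-2-yl)carbamate | COc1cc(OC(=O)NC(C)C)c([Si](C)(C)C)c(OC)c1CC=C(C)C
F10 | step 10 | dimethyl 2-[5-(methoxymethoxy)-2,2-dimethyl-2H-chromen-8-yl]propanedioate | COC(=O)C(C(=O)OC)c1ccc(OCOC)c2c1OC(C)(C)C=C2
A1 | alternative 1 | (6aR,11aR)-1,3-dimethoxy-9-(methoxymethoxy)-2-(3-methylbut-2-en-1-yl)-6a,11a-dihydro-6H-[1]benzofuro[3,2-c]chromene | COc1cc2c(c(OC)c1CC=C(C)C)[C@@H]3Oc4cc(OCOC)ccc4[C@@H]3CO2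
A2 | alternative 1 | 5,7-dimethoxy-6-(3-methylbut-2-en-1-yl)-2H-chromene | COc1cc2c(c(OC)c1CC=C(C)C)C=CCO2
A3 | alternative 1 | 2-iodo-5-(methoxymethoxy)phenol | COCOc1ccc(I)c(O)c1
A4 | alternative 1 | 2-[(3R)-5,7-dimethoxy-6-(3-methylbut-2-en-1-yl)-3,4-dihydro-2H-chromen-3-yl]-5-(methoxymethoxy)phenol | COc1cc2c(c(OC)c1CC=C(C)C)C[C@H](c1ccc(OCOC)cc1O)CO2
A5 | alternative 2 | (3R)-3-[5-(tert-butyldimethylsilyloxy)-2,2-dimethyl-2H-chromen-8-yl]-5,7-dimethoxy-6-(3-methylbut-2-en-1-yl)-3,4-dihydro-2H-chromen-2-ol (anomeric mixture) | COc1cc2c(c(OC)c1CC=C(C)C)C[C@H](c1ccc(O[Si](C)(C)C(C)(C)C)c3c1OC(C)(C)C=C3)C(O)O2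
A6 | alternative 2 | 2-[5-(tert-butyldimethylsilyloxy)-2,2-dimethyl-2H-chromen-8-yl]acetaldehyde | O=CCc1ccc(O[Si](C)(C)C(C)(C)C)c2c1OC(C)(C)C=C2
A7 | alternative 2 | 3,5-dimethoxy-4-(3-methylbut-2-en-1-yl)-2-[(4-methylbenzenesulfonyl)methyl]phenol | COc1cc(O)c(CS(=O)(=O)c2ccc(C)cc2)c(OC)c1CC=C(C)C
A8 | alternative 3 | 2-[(3R)-5,7-dimethoxy-6-(3-methylbut-2-en-1-yl)-3,4-dihydro-2H-chromen-3-yl]-5-[tri(propan-2-yl)silyloxy]phenol | COc1cc2c(c(OC)c1CC=C(C)C)C[C@H](c1ccc(O[Si](C(C)C)(C(C)C)C(C)C)cc1O)CO2
A9 | alternative 3 | (3E)-1-diazo-4-[(3R)-5,7-dimethoxy-6-(3-methylbut-2-en-1-yl)-3,4-dihydro-2H-chromen-3-yl]but-3-en-2-one | COc1cc2c(c(OC)c1CC=C(C)C)C[C@H](/C=C/C(=O)C=[N+]=[N-])CO2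
A10 | alternative 3 | (ethynyloxy)tri(propan-2-yl)silane | C#CO[Si](C(C)C)(C(C)C)C(C)C
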